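**Retrosynthetic overview**
- The target is taken back by hydrogenolysis, esterification of the top 3-hydroxyl and deallylation to trimer 23. Its top C4–middle C8 interflavan bond is cut to the C4-phenylsulfanyl top unit 15 and the benzylated procyanidin B2 3,3'-digallate 22, made from (−)-epicatechin 16 with each galloyl group put on at the monomer stage.
- Key disconnection: ring C of the top unit is cut at O1–C8a and at C3–C4. This gives the C4 carbanion of fluoroarene sulfide 6 (ring A plus C4) and the trans enol-ether epoxide 12 (O1, C2, C3, ring B). One anionic cascade (epoxide opening, then SNAr) makes both bonds.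
- Enabling feature: in ring A the oxygens on C5 and C7 are both meta to C8a, so a fluorine on C8a stays open to SNAr by O1. O1 on C2 and O3 on C3 are vicinal, so C3 can be the acetal carbon of an epoxide; its opening by C4 sets C3 by inversion and frees O1.
- Ring order: rings A and B are bought as benzenes; ring C of the top unit forms in the key step; rings C of the middle and bottom units come intact from 16. The middle–bottom interflavan bond is made first, then the top–middle bond.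

Key step: step 9

Remark: the target is read as epicatechin 3-O-gallate-(4β→8)-epicatechin 3-O-gallate-(4β→8)-epicatechin 3-O-gallate (every C2 and C3 R, both interflavan bonds 3,4-trans); C4 of 15 is allowed to form as a mixture of epimers because it passes through a planar cation in step 15.

**Route**

Step 1
Reactants: 1 1,3,5-trifluorobenzene
Product: 2 1,3-bis(benzyloxy)-5-fluorobenzene
Conditions: BnOH (2.1 equiv), NaH, NMP, 0 → 90 °C
Reagents that add atoms: benzyl alcohol, OCc1ccccc1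
Why: Twofold SNAr by sodium benzyloxide on the electron-poor arene; each alkoxy group that enters slows the next substitution, so the reaction should stop cleanly after two.

Step 2
Reactants: 2 1,3-bis(benzyloxy)-5-fluorobenzene
Product: 4 2,4-bis(benzyloxy)-6-fluorobenzaldehyde, via iminium salt 3 (not isolated)
Conditions: POCl3, DMF, 0 → 60 °C; then aq. NaOAc
Reagents that add atoms: N,N-dimethylformamide, CN(C)C=O; water, O
Why: Vilsmeier–Haack formylation of the electron-rich arene, expected para to one benzyloxy group and next to the small fluorine rather than at the position flanked by two benzyloxy groups.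

Step 3
Reactants: 4 2,4-bis(benzyloxy)-6-fluorobenzaldehyde
Product: 5 [2,4-bis(benzyloxy)-6-fluorophenyl]methanol
Conditions: NaBH4, THF–MeOH, 0 °C
Reagents that add atoms: none
Why: Borohydride reduction of an aromatic aldehyde, which leaves the aryl fluoride and benzyl ethers untouched.

Step 4
Reactants: 5 [2,4-bis(benzyloxy)-6-fluorophenyl]methanol
Product: 6 1,5-bis(benzyloxy)-3-fluoro-2-[(phenylsulfanyl)methyl]benzene
Conditions: PhSSPh, PBu3, THF, rt
Reagents that add atoms: diphenyl disulfide, c1ccc(SSc2ccccc2)cc1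
Why: Hata thioetherification, in which the alkoxyphosphonium salt of the primary benzylic alcohol is displaced by benzenethiolate.

Step 5
Reactants: 7 3,4-bis(benzyloxy)benzaldehyde and 8 malonic acid
Product: 9 (2E)-3-[3,4-bis(benzyloxy)phenyl]prop-2-enoic acid
Conditions: pyridine, piperidine (cat.), 90 °C
Reagents that add atoms: none
Why: Knoevenagel condensation in the Doebner modification, which should give the (E)-cinnamic acid after decarboxylation.

Step 6
Reactants: 9 (2E)-3-[3,4-bis(benzyloxy)phenyl]prop-2-enoic acid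
Product: 10 1,2-bis(benzyloxy)-4-[(E)-2-iodoethenyl]benzene
Conditions: N-iodosuccinimide, Et3N (cat.), CH2Cl2, rt
Reagents that add atoms: N-iodosuccinimide, O=C1CCC(=O)N1I
Why: Catalytic Hunsdiecker-type iododecarboxylation, which works best on electron-rich cinnamic acids and should give the (E)-vinyl iodide.

Step 7
Reactants: 10 1,2-bis(benzyloxy)-4-[(E)-2-iodoethenyl]benzene
Product: 11 1,2-bis(benzyloxy)-4-[(E)-2-(prop-2-en-1-yloxy)ethenyl]benzene
Conditions: allyl alcohol, CuI (10 mol %), 3,4,7,8-tetramethyl-1,10-phenanthroline (20 mol %), Cs2CO3, toluene, 80 °C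
Reagents that add atoms: prop-2-en-1-ol, C=CCO
Why: Ullmann-type CuI-catalysed C–O coupling of a vinyl iodide with a primary alcohol, which keeps the (E) geometry of the alkene.

Step 8
Reactants: 11 1,2-bis(benzyloxy)-4-[(E)-2-(prop-2-en-1-yloxy)ethenyl]benzene
Product: 12 (2S,3R)-2-(prop-2-en-1-yloxy)-3-[3,4-bis(benzyloxy)phenyl]oxirane
Conditions: D-fructose-derived Shi ketone (0.3 equiv), Oxone, K2CO3, Bu4NHSO4, MeCN–CH2(OMe)2–aq. borate buffer (pH 10.5), −10 °C; cold work-up, used crude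
Reagents that add atoms: potassium peroxymonosulfate (active part of Oxone), [K+].[O-]S(=O)(=O)OO
Why: Shi epoxidation, in which the chiral dioxirane attacks the electron-rich trans enol ether through the spiro transition state and, by analogy with trans-β-methylstyrene, should set the aryl-bearing carbon R and the alkoxy-bearing carbon S, while the isolated allyl double bond is far less reactive.

Step 9
Reactants: 6 1,5-bis(benzyloxy)-3-fluoro-2-[(phenylsulfanyl)methyl]benzene and 12 (2S,3R)-2-(prop-2-en-1-yloxy)-3-[3,4-bis(benzyloxy)phenyl]oxirane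
Product: 15 (2R,3S)-3-(allyloxy)-5,7-bis(benzyloxy)-2-[3,4-bis(benzyloxy)phenyl]-4-(phenylsulfanyl)-3,4-dihydro-2H-chromene (2,3-cis; C4 epimers), via lithiated sulfide 13 (not isolated), via lithium alkoxide 14 (not isolated)
Conditions: 6, n-BuLi (1.0 equiv), THF, −78 °C; 12, −78 → −30 °C; then DMPU, 50 °C
Reagents that add atoms: none
Why: Proposed new method: the lithiated benzyl sulfide 13 should attack the O,O-acetal carbon C3 of the trans epoxide 12 from the side opposite to the C3–O1 bond (SN2-type opening; the closest known reaction type is the opening of 1,2-anhydro sugars by organolithium and organocopper reagents at the anomeric carbon with inversion), which forms C3–C4 and releases O1 as the lithium alkoxide 14. On warming with DMPU this alkoxide should displace fluoride from C8a by intramolecular SNAr through a Meisenheimer-type transition state (6-exo-trig attack on the ring A carbon, as in the base-induced cyclisation of 3-(2-fluoroaryl)propan-1-ols to chromans), which forms O1–C8a and closes ring C. C2 is carried over unchanged from the epoxide, C3 is set by inversion at the trans-epoxide carbon so that the aryl group on C2 and the allyloxy group on C3 end up cis, and C4 forms as a mixture of epimers that is erased when C4 is ionised in step 15. The step needs attack at C3 and not at the benzylic C2, which the lone pair of O3 on C3 and the absence of a Lewis acid should secure; it needs ring closure through O1 only, which is secured because O3 is an allyl ether and no other alkoxide is present; and the fluoride is displaceable because both benzyloxy groups of ring A are meta to C8a and cannot deactivate it by resonance.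

Step 10
Reactants: 16 (−)-epicatechin
Product: 17 (2R,3R)-5,7-bis(benzyloxy)-2-[3,4-bis(benzyloxy)phenyl]-3,4-dihydro-2H-chromen-3-ol (5,7,3',4'-tetra-O-benzylepicatechin)
Conditions: BnBr, K2CO3, DMF, 0 °C → rt
Reagents that add atoms: benzyl bromide, BrCc1ccccc1
Why: Williamson ether synthesis, in which K2CO3 deprotonates only the four phenols and leaves the secondary alcohol free.

Step 11
Reactants: 17 5,7,3',4'-tetra-O-benzylepicatechin and 18 3,4,5-tris(benzyloxy)benzoic acid
Product: 19 5,7,3',4'-tetra-O-benzylepicatechin 3-O-[3,4,5-tris(benzyloxy)benzoate]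
Conditions: 18 (1.5 equiv), DCC, DMAP, CH2Cl2, rt
Reagents that add atoms: none
Why: Steglich esterification of the single secondary 3-hydroxyl group through the N-acylpyridinium ion, which leaves C2 and C3 untouched.

Step 12
Reactants: 17 5,7,3',4'-tetra-O-benzylepicatechin
Product: 20 (2R,3R,4S)-5,7-bis(benzyloxy)-2-[3,4-bis(benzyloxy)phenyl]-4-(2-ethoxyethoxy)-3,4-dihydro-2H-chromen-3-ol (4β ether)
Conditions: DDQ, 2-ethoxyethanol, CH2Cl2, rt
Reagents that add atoms: 2-ethoxyethanol, CCOCCO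
Why: DDQ oxidation by hydride abstraction at the benzylic C4, followed by capture of the cation by the alcohol anti to the C3 hydroxyl, which should give the 4β ether.

Step 13
Reactants: 20 4β-(2-ethoxyethoxy) ether and 18 3,4,5-tris(benzyloxy)benzoic acid
Product: 21 5,7,3',4'-tetra-O-benzyl-4β-(2-ethoxyethoxy)epicatechin 3-O-[3,4,5-tris(benzyloxy)benzoate]
Conditions: 18 (1.5 equiv), DCC, DMAP, CH2Cl2, 0 °C → rt
Reagents that add atoms: none
Why: Steglich esterification of the 3-hydroxyl group under non-acidic conditions, which the acid-labile benzylic C4 ether should survive.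

Step 14
Reactants: 21 galloylated 4β-(2-ethoxyethoxy) ether and 19 5,7,3',4'-tetra-O-benzylepicatechin 3-O-[3,4,5-tris(benzyloxy)benzoate]
Product: 22 octa-O-benzyl procyanidin B2 3,3'-bis[3,4,5-tris(benzyloxy)benzoate] (4β→8 dimer)
Conditions: TMSOTf (cat.), 19 (4 equiv), CH2Cl2, −78 → −40 °C
Reagents that add atoms: none
Why: Lewis-acid-mediated Friedel–Crafts-type interflavan coupling, in which TMSOTf ionises the C4 ether, the α-oriented 3-O-acyl group covers the α face of the cation by acyloxonium participation, and C8 of the excess nucleophile attacks from the β face, setting the new C4 centre 3,4-trans (4β).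

Step 15
Reactants: 15 C4-phenylsulfanyl top unit and 22 octa-O-benzyl procyanidin B2 3,3'-bis[3,4,5-tris(benzyloxy)benzoate]
Product: 23 3-O-allyl-5,7,3',4'-tetra-O-benzylepicatechin-(4β→8)-[5,7,3',4'-tetra-O-benzylepicatechin 3-O-(tri-O-benzylgallate)]-(4β→8)-[5,7,3',4'-tetra-O-benzylepicatechin 3-O-(tri-O-benzylgallate)]
Conditions: AgBF4, 22 (2 equiv), THF, 0 °C, dark
Reagents that add atoms: none
Why: Thiophilic activation of the C4 sulfide gives the benzylic cation, which the free C8 of the upper unit of 22 should attack anti to the axial 3-allyloxy group (Friedel–Crafts-type alkylation), so that both C4 epimers of 15 converge on the 4β (3,4-trans) bond.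

Step 16
Reactants: 23 3-O-allyl trimer digallate
Product: 25 dodeca-O-benzyl procyanidin C1 3',3''-bis[3,4,5-tris(benzyloxy)benzoate] with a free 3-hydroxyl group on the top unit, via prop-1-enyl ether 24 (not isolated)
Conditions: [Ir(cod)(PMePh2)2]PF6 (cat., H2-activated), THF, rt; then 0.1 M aq. HCl–acetone, rt
Reagents that add atoms: none
Why: Iridium-catalysed isomerisation of the allyl ether to the enol ether, followed by mild acid hydrolysis, conditions that should leave benzyl ethers, gallate esters and interflavan bonds intact.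

Step 17
Reactants: 25 trimer digallate with the free top 3-hydroxyl group and 18 3,4,5-tris(benzyloxy)benzoic acid
Product: 26 dodeca-O-benzyl procyanidin C1 3,3',3''-tris[3,4,5-tris(benzyloxy)benzoate]
Conditions: 18 (3 equiv), DCC, DMAP, CH2Cl2, rt
Reagents that add atoms: none
Why: Steglich esterification of the one remaining secondary 3-hydroxyl group, the usual way to galloylate a hindered flavan-3-ol.

Step 18
Reactants: 26 fully benzylated tri-O-gallate
Product: 27 procyanidin C1 3,3',3''-tri-O-gallate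
Conditions: H2 (1 atm), Pd(OH)2 on carbon, THF–MeOH–H2O, rt
Reagents that add atoms: none
Why: Hydrogenolysis of the twenty-one benzyl ethers, under which the gallate esters and the interflavan bonds should survive.

**Compound list**

1 | 1,3,5-trifluorobenzene | Fc1cc(F)cc(F)c1 | starting material
2 | 1,3-bis(benzyloxy)-5-fluorobenzene | Fc1cc(OCc2ccccc2)cc(OCc2ccccc2)c1 | intermediate
3 | N-{[2,4-bis(benzyloxy)-6-fluorophenyl]methylidene}-N-methylmethanaminium dichlorophosphate (iminium salt) | C[N+](C)=Cc1c(F)cc(OCc2ccccc2)cc1OCc1ccccc1.[O-]P(=O)(Cl)Cl | intermediate (not isolated)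
4 | 2,4-bis(benzyloxy)-6-fluorobenzaldehyde | O=Cc1c(F)cc(OCc2ccccc2)cc1OCc1ccccc1 | intermediate
5 | [2,4-bis(benzyloxy)-6-fluorophenyl]methanol | OCc1c(F)cc(OCc2ccccc2)cc1OCc1ccccc1 | intermediate
6 | 1,5-bis(benzyloxy)-3-fluoro-2-[(phenylsulfanyl)methyl]benzene | Fc1cc(OCc2ccccc2)cc(OCc2ccccc2)c1CSc1ccccc1 | intermediate
7 | 3,4-bis(benzyloxy)benzaldehyde | O=Cc1ccc(OCc2ccccc2)c(OCc2ccccc2)c1 | starting material
8 | malonic acid | OC(=O)CC(=O)O | starting material
9 | (2E)-3-[3,4-bis(benzyloxy)phenyl]prop-2-enoic acid | OC(=O)/C=C/c1ccc(OCc2ccccc2)c(OCc2ccccc2)c1 | intermediate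
10 | 1,2-bis(benzyloxy)-4-[(E)-2-iodoethenyl]benzene | I/C=C/c1ccc(OCc2ccccc2)c(OCc2ccccc2)c1 | intermediate
11 | 1,2-bis(benzyloxy)-4-[(E)-2-(prop-2-en-1-yloxy)ethenyl]benzene | C=CCO/C=C/c1ccc(OCc2ccccc2)c(OCc2ccccc2)c1 | intermediate
12 | (2S,3R)-2-(prop-2-en-1-yloxy)-3-[3,4-bis(benzyloxy)phenyl]oxirane (trans) | C=CCO[C@H]1O[C@@H]1c1ccc(OCc2ccccc2)c(OCc2ccccc2)c1 | intermediate
13 | {[2,4-bis(benzyloxy)-6-fluorophenyl](phenylsulfanyl)methyl}lithium (lithiated sulfide) | [Li]C(Sc1ccccc1)c1c(F)cc(OCc2ccccc2)cc1OCc1ccccc1 | intermediate (not isolated)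
14 | lithium (1R,2S)-2-(allyloxy)-3-[2,4-bis(benzyloxy)-6-fluorophenyl]-1-[3,4-bis(benzyloxy)phenyl]-3-(phenylsulfanyl)propan-1-olate (C3 epimers) | [Li]O[C@H](c1ccc(OCc2ccccc2)c(OCc2ccccc2)c1)[C@H](OCC=C)C(Sc1ccccc1)c1c(F)cc(OCc2ccccc2)cc1OCc1ccccc1 | intermediate (not isolated)
15 | (2R,3S)-3-(allyloxy)-5,7-bis(benzyloxy)-2-[3,4-bis(benzyloxy)phenyl]-4-(phenylsulfanyl)-3,4-dihydro-2H-chromene (2,3-cis; C4 epimers; C3 is S only because sulfur raises the rank of C4) | C=CCO[C@@H]1C(Sc2ccccc2)c2c(OCc3ccccc3)cc(OCc3ccccc3)cc2O[C@@H]1c1ccc(OCc2ccccc2)c(OCc2ccccc2)c1 | intermediate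
16 | (−)-epicatechin, (2R,3R) | O[C@@H]1Cc2c(O)cc(O)cc2O[C@@H]1c1ccc(O)c(O)c1 | starting material
17 | 5,7,3',4'-tetra-O-benzylepicatechin, (2R,3R) | O[C@@H]1Cc2c(OCc3ccccc3)cc(OCc3ccccc3)cc2O[C@@H]1c1ccc(OCc2ccccc2)c(OCc2ccccc2)c1 | intermediate
18 | 3,4,5-tris(benzyloxy)benzoic acid | OC(=O)c1cc(OCc2ccccc2)c(OCc2ccccc2)c(OCc2ccccc2)c1 | starting material
19 | 5,7,3',4'-tetra-O-benzylepicatechin 3-O-[3,4,5-tris(benzyloxy)benzoate], (2R,3R) | O=C(O[C@@H]1Cc2c(OCc3ccccc3)cc(OCc3ccccc3)cc2O[C@@H]1c1ccc(OCc2ccccc2)c(OCc2ccccc2)c1)c1cc(OCc2ccccc2)c(OCc2ccccc2)c(OCc2ccccc2)c1 | intermediate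
20 | (2R,3R,4S)-5,7,3',4'-tetra-O-benzyl-4-(2-ethoxyethoxy)epicatechin (4β, 3,4-trans) | O[C@@H]1[C@@H](OCCOCC)c2c(OCc3ccccc3)cc(OCc3ccccc3)cc2O[C@@H]1c1ccc(OCc2ccccc2)c(OCc2ccccc2)c1 | intermediate
21 | (2R,3R,4S)-5,7,3',4'-tetra-O-benzyl-4-(2-ethoxyethoxy)epicatechin 3-O-[3,4,5-tris(benzyloxy)benzoate] (4β, 3,4-trans) | O=C(O[C@@H]1[C@@H](OCCOCC)c2c(OCc3ccccc3)cc(OCc3ccccc3)cc2O[C@@H]1c1ccc(OCc2ccccc2)c(OCc2ccccc2)c1)c1cc(OCc2ccccc2)c(OCc2ccccc2)c(OCc2ccccc2)c1 | intermediate
22 | octa-O-benzyl procyanidin B2 3,3'-bis[3,4,5-tris(benzyloxy)benzoate], epicatechin-(4β→8)-epicatechin with all eight phenols benzylated and both 3-hydroxyl groups galloylated | O=C(O[C@@H]1[C@@H](c2c(OCc3ccccc3)cc(OCc3ccccc3)c3c2O[C@H](c2ccc(OCc4ccccc4)c(OCc4ccccc4)c2)[C@H](OC(=O)c2cc(OCc4ccccc4)c(OCc4ccccc4)c(OCc4ccccc4)c2)C3)c2c(OCc3ccccc3)cc(OCc3ccccc3)cc2O[C@@H]1c1ccc(OCc2ccccc2)c(OCc2ccccc2)c1)c1cc(OCc2ccccc2)c(OCc2ccccc2)c(OCc2ccccc2)c1 | intermediate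
23 | dodeca-O-benzyl procyanidin C1 with an allyl ether on O3 of the top unit and tri-O-benzylgallate esters on O3 of the middle and bottom units | O=C(O[C@@H]1[C@@H](c2c(OCc3ccccc3)cc(OCc3ccccc3)c3c2O[C@H](c2ccc(OCc4ccccc4)c(OCc4ccccc4)c2)[C@H](OC(=O)c2cc(OCc4ccccc4)c(OCc4ccccc4)c(OCc4ccccc4)c2)C3)c2c(OCc3ccccc3)cc(OCc3ccccc3)c([C@H]3c4c(OCc5ccccc5)cc(OCc5ccccc5)cc4O[C@H](c4ccc(OCc5ccccc5)c(OCc5ccccc5)c4)[C@@H]3OCC=C)c2O[C@@H]1c1ccc(OCc2ccccc2)c(OCc2ccccc2)c1)c1cc(OCc2ccccc2)c(OCc2ccccc2)c(OCc2ccccc2)c1 | intermediate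
24 | the (E)-prop-1-enyl ether isomer of 23 | O=C(O[C@@H]1[C@@H](c2c(OCc3ccccc3)cc(OCc3ccccc3)c3c2O[C@H](c2ccc(OCc4ccccc4)c(OCc4ccccc4)c2)[C@H](OC(=O)c2cc(OCc4ccccc4)c(OCc4ccccc4)c(OCc4ccccc4)c2)C3)c2c(OCc3ccccc3)cc(OCc3ccccc3)c([C@H]3c4c(OCc5ccccc5)cc(OCc5ccccc5)cc4O[C@H](c4ccc(OCc5ccccc5)c(OCc5ccccc5)c4)[C@@H]3O/C=C/C)c2O[C@@H]1c1ccc(OCc2ccccc2)c(OCc2ccccc2)c1)c1cc(OCc2ccccc2)c(OCc2ccccc2)c(OCc2ccccc2)c1 | intermediate (not isolated)
25 | dodeca-O-benzyl procyanidin C1 3',3''-bis[3,4,5-tris(benzyloxy)benzoate] (middle and bottom units galloylated; free 3-hydroxyl group on the top unit) | O=C(O[C@@H]1[C@@H](c2c(OCc3ccccc3)cc(OCc3ccccc3)c3c2O[C@H](c2ccc(OCc4ccccc4)c(OCc4ccccc4)c2)[C@H](OC(=O)c2cc(OCc4ccccc4)c(OCc4ccccc4)c(OCc4ccccc4)c2)C3)c2c(OCc3ccccc3)cc(OCc3ccccc3)c([C@H]3c4c(OCc5ccccc5)cc(OCc5ccccc5)cc4O[C@H](c4ccc(OCc5ccccc5)c(OCc5ccccc5)c4)[C@@H]3O)c2O[C@@H]1c1ccc(OCc2ccccc2)c(OCc2ccccc2)c1)c1cc(OCc2ccccc2)c(OCc2ccccc2)c(OCc2ccccc2)c1 | intermediate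
26 | dodeca-O-benzyl procyanidin C1 3,3',3''-tris[3,4,5-tris(benzyloxy)benzoate] | O=C(O[C@@H]1[C@@H](c2c(OCc3ccccc3)cc(OCc3ccccc3)c3c2O[C@H](c2ccc(OCc4ccccc4)c(OCc4ccccc4)c2)[C@H](OC(=O)c2cc(OCc4ccccc4)c(OCc4ccccc4)c(OCc4ccccc4)c2)C3)c2c(OCc3ccccc3)cc(OCc3ccccc3)c([C@H]3c4c(OCc5ccccc5)cc(OCc5ccccc5)cc4O[C@H](c4ccc(OCc5ccccc5)c(OCc5ccccc5)c4)[C@@H]3OC(=O)c3cc(OCc4ccccc4)c(OCc4ccccc4)c(OCc4ccccc4)c3)c2O[C@@H]1c1ccc(OCc2ccccc2)c(OCc2ccccc2)c1)c1cc(OCc2ccccc2)c(OCc2ccccc2)c(OCc2ccccc2)c1 | intermediate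
27 | procyanidin C1 3,3',3''-tri-O-gallate | O=C(O[C@@H]1[C@@H](c2c(O)cc(O)c3c2O[C@H](c2ccc(O)c(O)c2)[C@H](OC(=O)c2cc(O)c(O)c(O)c2)C3)c2c(O)cc(O)c([C@H]3c4c(O)cc(O)cc4O[C@H](c4ccc(O)c(O)c4)[C@@H]3OC(=O)c3cc(O)c(O)c(O)c3)c2O[C@@H]1c1ccc(O)c(O)c1)c1cc(O)c(O)c(O)c1 | target

**Step count and risks**

Total step count: 18. Longest linear sequence: 9 steps (steps 1, 2, 3, 4, 9, 15, 16, 17, 18; the branch through steps 5 to 8 is equally long).

Steps most likely to fail:

Step 9. What may go wrong: opening of the epoxide at the benzylic carbon C2 instead of the acetal carbon C3; lithium-induced rearrangement of the epoxide to a carbonyl compound before the carbanion arrives; or loss of allyloxide by β-elimination from the open-chain alkoxide before ring C closes. The fallback uses known chemistry from the chiral pool; it sets out from 17 and comes back at 15. O-Allylation of 17 (NaH, allyl bromide, DMF) should give 3-O-allyl-5,7,3',4'-tetra-O-benzylepicatechin F1. DDQ oxidation of F1 in the presence of 2-ethoxyethanol should give 3-O-allyl-5,7,3',4'-tetra-O-benzyl-4β-(2-ethoxyethoxy)epicatechin F2. Acid-mediated exchange of F2 with benzenethiol (BF3·OEt2, CH2Cl2, −78 °C) should then give 15 as its 4β epimer.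

Step 8. What may go wrong: hydrolytic or base-induced opening of the acetal-type epoxide in the aqueous buffer, or incomplete facial selectivity of the dioxirane. The fallback sets out from 11 and comes back at 23. Epoxidation of 11 with dimethyldioxirane in dry acetone at −40 °C should give, without water, the racemic trans epoxide rac-2-(prop-2-en-1-yloxy)-3-[3,4-bis(benzyloxy)phenyl]oxirane F3. Run on F3, the sequence of step 9 should give the racemic 2,3-cis sulfide rac-15 F4. Coupling of F4 with the enantiopure dimer 22 as in step 15 should give 23 together with its diastereomer that carries the enantiomeric top unit, 3-O-allyl-tetra-O-benzyl-ent-epicatechin-(4α→8)-[tetra-O-benzylepicatechin 3-O-(tri-O-benzylgallate)]-(4β→8)-[tetra-O-benzylepicatechin 3-O-(tri-O-benzylgallate)] F5. The two are separated by chromatography and 23 is carried on.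

Step 15. What may go wrong: self-condensation of the cation with ring A of unreacted 15 (oligomerisation), attack through C6 instead of C8, or acid-induced scrambling of the interflavan bonds under stoichiometric silver conditions. The fallback sets out from 15 and comes back at 23. Silver-assisted solvolysis of 15 in a large excess of ethane-1,2-diol (AgBF4, 2,6-di-tert-butylpyridine, THF) should give the oxygen donor 3-O-allyl-5,7,3',4'-tetra-O-benzyl-4β-(2-hydroxyethoxy)epicatechin F6. TMSOTf-catalysed coupling of F6 with 22 (CH2Cl2, −78 °C), the catalytic oxygen-donor mode already used in step 14, should then give 23.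

Further compounds
F1 | step 9 | 3-O-allyl-5,7,3',4'-tetra-O-benzylepicatechin | C=CCO[C@@H]1Cc2c(OCc3ccccc3)cc(OCc3ccccc3)cc2O[C@@H]1c1ccc(OCc2ccccc2)c(OCc2ccccc2)c1
F2 | step 9 | 3-O-allyl-5,7,3',4'-tetra-O-benzyl-4β-(2-ethoxyethoxy)epicatechin | C=CCO[C@@H]1[C@@H](OCCOCC)c2c(OCc3ccccc3)cc(OCc3ccccc3)cc2O[C@@H]1c1ccc(OCc2ccccc2)c(OCc2ccccc2)c1
F3 | step 8 | rac-trans-2-(prop-2-en-1-yloxy)-3-[3,4-bis(benzyloxy)phenyl]oxirane (both enantiomers) | C=CCO[C@H]1O[C@@H]1c1ccc(OCc2ccccc2)c(OCc2ccccc2)c1.C=CCO[C@@H]1O[C@H]1c1ccc(OCc2ccccc2)c(OCc2ccccc2)c1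
F4 | step 8 | racemic 2,3-cis-3-(allyloxy)-5,7-bis(benzyloxy)-2-[3,4-bis(benzyloxy)phenyl]-4-(phenylsulfanyl)-3,4-dihydro-2H-chromene (both enantiomers, C4 epimers) | C=CCO[C@@H]1C(Sc2ccccc2)c2c(OCc3ccccc3)cc(OCc3ccccc3)cc2O[C@@H]1c1ccc(OCc2ccccc2)c(OCc2ccccc2)c1.C=CCO[C@H]1C(Sc2ccccc2)c2c(OCc3ccccc3)cc(OCc3ccccc3)cc2O[C@H]1c1ccc(OCc2ccccc2)c(OCc2ccccc2)c1
F5 | step 8 | 3-O-allyl-tetra-O-benzyl-ent-epicatechin-(4α→8)-[tetra-O-benzylepicatechin 3-O-(tri-O-benzylgallate)]-(4β→8)-[tetra-O-benzylepicatechin 3-O-(tri-O-benzylgallate)] (diastereomer of 23) | O=C(O[C@@H]1[C@@H](c2c(OCc3ccccc3)cc(OCc3ccccc3)c3c2O[C@H](c2ccc(OCc4ccccc4)c(OCc4ccccc4)c2)[C@H](OC(=O)c2cc(OCc4ccccc4)c(OCc4ccccc4)c(OCc4ccccc4)c2)C3)c2c(OCc3ccccc3)cc(OCc3ccccc3)c([C@@H]3c4c(OCc5ccccc5)cc(OCc5ccccc5)cc4O[C@@H](c4ccc(OCc5ccccc5)c(OCc5ccccc5)c4)[C@H]3OCC=C)c2O[C@@H]1c1ccc(OCc2ccccc2)c(OCc2ccccc2)c1)c1cc(OCc2ccccc2)c(OCc2ccccc2)c(OCc2ccccc2)c1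
F6 | step 15 | 3-O-allyl-5,7,3',4'-tetra-O-benzyl-4β-(2-hydroxyethoxy)epicatechin | C=CCO[C@@H]1[C@@H](OCCO)c2c(OCc3ccccc3)cc(OCc3ccccc3)cc2O[C@@H]1c1ccc(OCc2ccccc2)c(OCc2ccccc2)c1
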